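**Retrosynthetic overview**
1. The γ-lactone is the last ring. O8 closes on the C12 ester once the silyl groups are removed, as in the natural hydroxy acid → olide step.
2. The ten-membered carbocycle is the first ring, made by forming C6–C7 in an acyclic, pre-oxidised farnesyl chain. An allylic C6 gem-diester loses one carboxylate (in place of diphosphate), the distal C7=C11 π bond captures the acyloxyallyl cation, and Me3Si+ leaves in place of H+. This one step sets C6, C7, the 6-ester and C11=C13.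
3. The chain is joined at C3–C4 by an enantioselective Nozaki–Hiyama–Kishi coupling of a β,γ-unsaturated aldehyde (C1–C3, C7–C14) with a 2-iodoallyl ester (C4–C6, C15).
4. The aldehyde half comes from geranyl acetate: ozonolysis, D-proline aminoxylation (C8), Wittig olefination (C11–C13) and CO (C3).
5. The iodide half comes from 3,3-diethoxypropyne and CH2O: directed hydrozirconation–iodination, then esterification with (R)-2-methylbutanoic acid.

Assumption: (2R)-2-methylbutanoic acid is bought as the single enantiomer, and locants C1–C15 follow germacrane numbering (C6–C7 is the farnesyl C1–C10 bond).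

**Step 1**
Reactants: 1 methyl (triphenylphosphoranylidene)acetate (2 equiv); 2 (iodomethyl)trimethylsilane
Product: 4 methyl 2-(triphenylphosphoranylidene)-3-(trimethylsilyl)propanoate, via phosphonium iodide 3 (not isolated)
Conditions: EtOAc, reflux, 16 h; filter off the phosphonium salt
Reagents that add atoms: none
Why: The primary iodide C-alkylates the stabilised ylide and the second equivalent of 1 deprotonates the salt (ylide alkylation with transylidation), giving the β-silyl ylide without creating a stereocentre.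

**Step 2**
Reactants: 5 geranyl acetate
Product: 7 (2E)-3-methyl-6-oxohex-2-en-1-yl acetate, via ozonide 6 (not isolated)
Conditions: O3 (1.0 equiv, Sudan red end point), CH2Cl2, −78 °C; then Me2S, −78 °C to rt
Reagents that add atoms: ozone [O-][O+]=O
Why: This is a chemoselective ozonolysis (Criegee mechanism, reductive work-up) in which the allylic acetate deactivates the 2,3-alkene, so only the isopropylidene end is cleaved and the E-alkene (later C1=C10) survives.

**Step 3**
Reactants: 7 (2E)-3-methyl-6-oxohex-2-en-1-yl acetate; 4 methyl 2-(triphenylphosphoranylidene)-3-(trimethylsilyl)propanoate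
Product: 9 methyl (2Z,4S,6E)-8-acetoxy-4-(anilinooxy)-6-methyl-2-[(trimethylsilyl)methyl]octa-2,6-dienoate, via aminoxy aldehyde 8 (not isolated)
Conditions: D-proline (20 mol %), PhNO (0.95 equiv), MeCN, −20 °C; then 4, 0 °C to rt
Reagents that add atoms: nitrosobenzene O=Nc1ccccc1
Why: Proline-catalysed α-aminoxylation (enamine attack on the oxygen of PhNO in the hydrogen-bonded Houk–List transition state) with D-proline gives the S centre that becomes C8, and the one-pot Wittig olefination with the stabilised ylide places C8 trans to the ester and cis to CH2SiMe3.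

**Step 4**
Reactants: 9 methyl (2Z,4S,6E)-8-acetoxy-4-(anilinooxy)-6-methyl-2-[(trimethylsilyl)methyl]octa-2,6-dienoate
Product: 11 methyl (2Z,4S,6E)-4,8-dihydroxy-6-methyl-2-[(trimethylsilyl)methyl]octa-2,6-dienoate, via hydroxy acetate 10 (not isolated)
Conditions: Cu(OAc)2 (30 mol %), MeOH, rt; then K2CO3 (0.3 equiv), 0 °C
Reagents that add atoms: none
Why: Copper-catalysed N–O cleavage of the O-anilino group is followed by carbonate-catalysed transesterification of the primary acetate; C8 is untouched, and the γ-hydroxy enoate cannot lactonise because C8 and the ester are trans.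

**Step 5**
Reactants: 11 methyl (2Z,4S,6E)-4,8-dihydroxy-6-methyl-2-[(trimethylsilyl)methyl]octa-2,6-dienoate
Product: 13 methyl (2Z,4S,6E)-8-chloro-4-hydroxy-6-methyl-2-[(trimethylsilyl)methyl]octa-2,6-dienoate, via primary mesylate 12 (not isolated)
Conditions: MsCl (1.05 equiv), 2,4,6-collidine, LiCl (4 equiv), DMF, 0 °C
Reagents that add atoms: lithium chloride [Li+].[Cl-]
Why: In this Collington–Meyers allylic chlorination the primary allylic alcohol is mesylated much faster than the hindered C8 alcohol next to the electron-poor alkene, and chloride displaces it by SN2 without allylic shift or loss of E geometry.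

**Step 6**
Reactants: 13 methyl (2Z,4S,6E)-8-chloro-4-hydroxy-6-methyl-2-[(trimethylsilyl)methyl]octa-2,6-dienoate
Product: 14 methyl (2Z,4S,6E)-4-hydroxy-6-methyl-9-oxo-2-[(trimethylsilyl)methyl]nona-2,6-dienoate
Conditions: Pd(PPh3)4 (4 mol %), CO (3 atm), Bu3SnH (1.1 equiv, added over 3 h), THF, 50 °C
Reagents that add atoms: carbon monoxide [C-]#[O+]
Why: In this Stille-type carbonylative formylation the allyl chloride adds to zerovalent palladium, CO inserts at the primary terminus and tin hydride delivers hydrogen, so C3 enters as a β,γ-unsaturated aldehyde under neutral conditions that avoid conjugation.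

**Step 7**
Reactants: 15 3,3-diethoxyprop-1-yne
Product: 19 (2E)-4,4-diethoxy-2-iodobut-2-en-1-ol, via lithium acetylide 16 (not isolated), via lithium alkoxide 17 (not isolated), via alkenylzirconocene 18 (not isolated)
Conditions: n-BuLi, THF, −78 °C; (CH2O)n (1.0 equiv), to rt; Cp2ZrHCl (1.6 equiv), rt, dark; I2, −78 °C; H2O
Reagents that add atoms: formaldehyde (from paraformaldehyde) C=O; iodine II
Why: Acetylide hydroxymethylation gives directly the lithium propargylic alkoxide needed for alkoxide-directed syn-hydrozirconation, which places Zr next to CH2OLi, and iodinolysis with retention leaves CH2OH and the acetal carbon cis (the later C4=C5 geometry).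

**Step 8**
Reactants: 19 (2E)-4,4-diethoxy-2-iodobut-2-en-1-ol; 20 (2R)-2-methylbutanoic acid
Product: 21 (2E)-4,4-diethoxy-2-iodobut-2-en-1-yl (2R)-2-methylbutanoate
Conditions: DCC, DMAP (5 mol %), CH2Cl2, 0 °C
Reagents that add atoms: none
Why: Steglich esterification at 0 °C with little DMAP installs the 15-O-acyl group, and the simple α-alkyl centre of the acid does not epimerise.

**Step 9**
Reactants: 14 methyl (2Z,4S,6E)-4-hydroxy-6-methyl-9-oxo-2-[(trimethylsilyl)methyl]nona-2,6-dienoate; 21 (2E)-4,4-diethoxy-2-iodobut-2-en-1-yl (2R)-2-methylbutanoate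
Product: 22 methyl (2Z,4S,6E,9R,10E)-12,12-diethoxy-4,9-dihydroxy-6-methyl-10-({[(2R)-2-methylbutanoyl]oxy}methyl)-2-[(trimethylsilyl)methyl]dodeca-2,6,10-trienoate
Conditions: CrCl2 (4 equiv), NiCl2 (2 mol %), chiral oxazoline–sulfonamide ligand (4.4 equiv, the enantiomer that directs Si-face attack, recovered), Et3N, THF, rt
Reagents that add atoms: none
Why: In this asymmetric Nozaki–Hiyama–Kishi alkenylation the alkenylchromium forms with retention of alkene geometry, tolerates the free OH, esters, acetal and allylsilane, and under ligand control adds to the Si face of the aldehyde to set C3 as R.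

**Step 10**
Reactants: 22 methyl (2Z,4S,6E,9R,10E)-12,12-diethoxy-4,9-dihydroxy-6-methyl-10-({[(2R)-2-methylbutanoyl]oxy}methyl)-2-[(trimethylsilyl)methyl]dodeca-2,6,10-trienoate
Product: 25 methyl (2Z,4S,6E,9R,10E)-4,9-bis{[tert-butyl(dimethyl)silyl]oxy}-6-methyl-10-({[(2R)-2-methylbutanoyl]oxy}methyl)-12-oxo-2-[(trimethylsilyl)methyl]dodeca-2,6,10-trienoate, via bis-silyl ether acetal 23 (not isolated), via lutidinium salt 24 (not isolated)
Conditions: TBSOTf (5 equiv), 2,6-lutidine (7 equiv), CH2Cl2, 0 °C; then H2O, rt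
Reagents that add atoms: tert-butyldimethylsilyl triflate CC(C)(C)[Si](C)(C)OS(=O)(=O)C(F)(F)F; water O
Why: The silyl triflate–lutidine pair silylates both alcohols and also ionises the allylic acetal to a pyridinium salt that water converts to the aldehyde under non-acidic conditions; the enal is the thermodynamic isomer (CHO cis to the smaller CH2O-acyl group), so the geometry holds.

**Step 11**
Reactants: 25 methyl (2Z,4S,6E,9R,10E)-4,9-bis{[tert-butyl(dimethyl)silyl]oxy}-6-methyl-10-({[(2R)-2-methylbutanoyl]oxy}methyl)-12-oxo-2-[(trimethylsilyl)methyl]dodeca-2,6,10-trienoate; 20 (2R)-2-methylbutanoic acid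
Product: 27 methyl (2Z,4S,6E,9R,10E)-4,9-bis{[tert-butyl(dimethyl)silyl]oxy}-6-methyl-12,12-bis{[(2R)-2-methylbutanoyl]oxy}-10-({[(2R)-2-methylbutanoyl]oxy}methyl)-2-[(trimethylsilyl)methyl]dodeca-2,6,10-trienoate, via acid anhydride 26 (not isolated)
Conditions: 20 (6 equiv), DCC (3 equiv), CH2Cl2, 0 °C, filter; then 25 (0.3 M), Sc(OTf)3 (2 mol %), −20 °C, 30 min; pyridine quench
Reagents that add atoms: none
Why: This is a Lewis-acid-catalysed acylal formation from aldehyde and anhydride; at about 1 M anhydride, carboxylate capture of the transient cation is far faster than attack by the electron-poor allylsilane, and the short cold exposure spares the secondary TBS ethers.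

**Step 12**
Reactants: 27 methyl (2Z,4S,6E,9R,10E)-4,9-bis{[tert-butyl(dimethyl)silyl]oxy}-6-methyl-12,12-bis{[(2R)-2-methylbutanoyl]oxy}-10-({[(2R)-2-methylbutanoyl]oxy}methyl)-2-[(trimethylsilyl)methyl]dodeca-2,6,10-trienoate
Product: 29 methyl (3R,6R,7S,8S)-3,8-bis{[tert-butyl(dimethyl)silyl]oxy}-6,15-bis{[(2R)-2-methylbutanoyl]oxy}germacra-1(10)E,4E,11(13)-trien-12-oate, via acyloxyallyl cation 28 (not isolated)
Conditions: TMSOTf (1.2 equiv), 2,6-di-tert-butyl-4-methylpyridine (2 equiv), CH2Cl2, −78 °C, 27 added by syringe pump over 10 h (final 0.5 mM); aq NaHCO3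
Reagents that add atoms: none
Why: Proposed new method: TMSOTf silylates one acyloxy group of the allylic gem-diester and expels it as the silyl ester, just as diphosphate leaves farnesyl diphosphate, and the (E)-1-acyloxyallyl cation 28 is a much stronger electrophile than a Lewis acid–enal complex, which the weakly nucleophilic 2-carbomethoxy allylsilane needs; the central C1=C10 alkene cannot reach this cation, because a six- or seven-membered ring would have to contain the E C4=C5 bond, so under pseudo-high dilution C7 attacks C6 with anti loss of Me3Si+ (regenerating TMSOTf) to form C11=C13; A(1,3) strain with the cis CH2SiMe3 group holds H8 in the alkene plane, so the tethered cation attacks the C7 face that carries C9 and is anti to OTBS (7,8-trans), and a crown-like transition state keeps 6-O-acyl, C11 and 8-OTBS pseudo-equatorial (H6/H7 anti), which gives the configuration of the target; the closest known reaction types are the Hosomi–Sakurai allylation of acylals to homoallylic esters, Prins macrocyclisations and the BF3-promoted closure of ten-membered carbocycles from allylstannane–ynals.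

**Step 13**
Reactants: 29 methyl (3R,6R,7S,8S)-3,8-bis{[tert-butyl(dimethyl)silyl]oxy}-6,15-bis{[(2R)-2-methylbutanoyl]oxy}germacra-1(10)E,4E,11(13)-trien-12-oate
Product: 31 (3R,6R,7R,8S)-3-hydroxy-6,15-bis{[(2R)-2-methylbutanoyl]oxy}germacra-1(10)E,4E,11(13)-trien-12,8-olide (CNP0164325.1), via dihydroxy ester 30 (not isolated)
Conditions: HF·pyridine, pyridine, THF, 0 °C to rt (kept below 30 °C)
Reagents that add atoms: none
Why: Buffered fluoride desilylation frees O3 and O8, and O8 closes on the neighbouring C12 methyl ester (5-exo-trig lactonisation, trans-fused); O6 is already acylated, so only the 8,12-olide can form, and the mild buffered conditions avoid transannular cyclisation and Cope rearrangement.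

**Compound list**
1 | methyl (triphenylphosphoranylidene)acetate | COC(=O)C=P(c1ccccc1)(c1ccccc1)c1ccccc1 | starting material
2 | (iodomethyl)trimethylsilane | C[Si](C)(C)CI | starting material
3 | [1-methoxy-1-oxo-3-(trimethylsilyl)propan-2-yl]triphenylphosphonium iodide | COC(=O)C(C[Si](C)(C)C)[P+](c1ccccc1)(c1ccccc1)c1ccccc1.[I-] | intermediate
4 | methyl 2-(triphenylphosphoranylidene)-3-(trimethylsilyl)propanoate | COC(=O)C(C[Si](C)(C)C)=P(c1ccccc1)(c1ccccc1)c1ccccc1 | intermediate
5 | geranyl acetate | CC(C)=CCC/C(C)=C/COC(C)=O | starting material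
6 | 6,7-ozonide (1,2,4-trioxolane) of geranyl acetate | CC1(C)OOC(CC/C(C)=C/COC(C)=O)O1 | intermediate
7 | (2E)-3-methyl-6-oxohex-2-en-1-yl acetate | O=CCC/C(C)=C/COC(C)=O | intermediate
8 | (2E,5S)-5-(anilinooxy)-3-methyl-6-oxohex-2-en-1-yl acetate | O=C[C@@H](ONc1ccccc1)C/C(C)=C/COC(C)=O | intermediate
9 | methyl (2Z,4S,6E)-8-acetoxy-4-(anilinooxy)-6-methyl-2-[(trimethylsilyl)methyl]octa-2,6-dienoate | COC(=O)/C(C[Si](C)(C)C)=C/[C@@H](ONc1ccccc1)C/C(C)=C/COC(C)=O | intermediate
10 | methyl (2Z,4S,6E)-8-acetoxy-4-hydroxy-6-methyl-2-[(trimethylsilyl)methyl]octa-2,6-dienoate | COC(=O)/C(C[Si](C)(C)C)=C/[C@@H](O)C/C(C)=C/COC(C)=O | intermediate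
11 | methyl (2Z,4S,6E)-4,8-dihydroxy-6-methyl-2-[(trimethylsilyl)methyl]octa-2,6-dienoate | COC(=O)/C(C[Si](C)(C)C)=C/[C@@H](O)C/C(C)=C/CO | intermediate
12 | methyl (2Z,4S,6E)-4-hydroxy-6-methyl-8-(mesyloxy)-2-[(trimethylsilyl)methyl]octa-2,6-dienoate | COC(=O)/C(C[Si](C)(C)C)=C/[C@@H](O)C/C(C)=C/COS(C)(=O)=O | intermediate
13 | methyl (2Z,4S,6E)-8-chloro-4-hydroxy-6-methyl-2-[(trimethylsilyl)methyl]octa-2,6-dienoate | COC(=O)/C(C[Si](C)(C)C)=C/[C@@H](O)C/C(C)=C/CCl | intermediate
14 | methyl (2Z,4S,6E)-4-hydroxy-6-methyl-9-oxo-2-[(trimethylsilyl)methyl]nona-2,6-dienoate | COC(=O)/C(C[Si](C)(C)C)=C/[C@@H](O)C/C(C)=C/CC=O | intermediate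
15 | 3,3-diethoxyprop-1-yne | C#CC(OCC)OCC | starting material
16 | lithium 3,3-diethoxyprop-1-yn-1-ide | [Li]C#CC(OCC)OCC | intermediate
17 | lithium 4,4-diethoxybut-2-yn-1-olate | [Li]OCC#CC(OCC)OCC | intermediate
18 | chloro[(1E)-3,3-diethoxy-1-(lithiooxymethyl)prop-1-enyl]zirconocene (Zr cis to the vinyl H) | [Li]OC/C(=C\C(OCC)OCC)[Zr](Cl)(C1C=CC=C1)C1C=CC=C1 | intermediate
19 | (2E)-4,4-diethoxy-2-iodobut-2-en-1-ol | OC/C(I)=C\C(OCC)OCC | intermediate
20 | (2R)-2-methylbutanoic acid | CC[C@@H](C)C(=O)O | starting material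
21 | (2E)-4,4-diethoxy-2-iodobut-2-en-1-yl (2R)-2-methylbutanoate | CC[C@@H](C)C(=O)OC/C(I)=C\C(OCC)OCC | intermediate
22 | methyl (2Z,4S,6E,9R,10E)-12,12-diethoxy-4,9-dihydroxy-6-methyl-10-({[(2R)-2-methylbutanoyl]oxy}methyl)-2-[(trimethylsilyl)methyl]dodeca-2,6,10-trienoate | COC(=O)/C(C[Si](C)(C)C)=C/[C@@H](O)C/C(C)=C/C[C@@H](O)/C(COC(=O)[C@H](C)CC)=C/C(OCC)OCC | intermediate
23 | 4,9-bis-O-TBS ether of 22 | COC(=O)/C(C[Si](C)(C)C)=C/[C@@H](O[Si](C)(C)C(C)(C)C)C/C(C)=C/C[C@@H](O[Si](C)(C)C(C)(C)C)/C(COC(=O)[C@H](C)CC)=C/C(OCC)OCC | intermediate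
24 | 12-ethoxy-12-(2,6-dimethylpyridinium-1-yl) triflate derived from 23 | COC(=O)/C(C[Si](C)(C)C)=C/[C@@H](O[Si](C)(C)C(C)(C)C)C/C(C)=C/C[C@@H](O[Si](C)(C)C(C)(C)C)/C(COC(=O)[C@H](C)CC)=C/C(OCC)[n+]1c(C)cccc1C.[O-]S(=O)(=O)C(F)(F)F | intermediate
25 | methyl (2Z,4S,6E,9R,10E)-4,9-bis(TBSO)-6-methyl-10-({[(2R)-2-methylbutanoyl]oxy}methyl)-12-oxo-2-[(trimethylsilyl)methyl]dodeca-2,6,10-trienoate | COC(=O)/C(C[Si](C)(C)C)=C/[C@@H](O[Si](C)(C)C(C)(C)C)C/C(C)=C/C[C@@H](O[Si](C)(C)C(C)(C)C)/C(COC(=O)[C@H](C)CC)=C/C=O | intermediate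
26 | (2R)-2-methylbutanoic anhydride | CC[C@@H](C)C(=O)OC(=O)[C@H](C)CC | intermediate
27 | 12,12-bis[(2R)-2-methylbutanoyloxy] acylal of 25 | COC(=O)/C(C[Si](C)(C)C)=C/[C@@H](O[Si](C)(C)C(C)(C)C)C/C(C)=C/C[C@@H](O[Si](C)(C)C(C)(C)C)/C(COC(=O)[C@H](C)CC)=C/C(OC(=O)[C@H](C)CC)OC(=O)[C@H](C)CC | intermediate
28 | (E)-1-acyloxyallyl cation (C6) triflate derived from 27 | COC(=O)/C(C[Si](C)(C)C)=C/[C@@H](O[Si](C)(C)C(C)(C)C)C/C(C)=C/C[C@@H](O[Si](C)(C)C(C)(C)C)/C(COC(=O)[C@H](C)CC)=C/C=[O+]C(=O)[C@H](C)CC.[O-]S(=O)(=O)C(F)(F)F | intermediate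
29 | methyl (3R,6R,7S,8S)-3,8-bis(TBSO)-6,15-bis{[(2R)-2-methylbutanoyl]oxy}germacra-1(10)E,4E,11(13)-trien-12-oate | C=C(C(=O)OC)[C@@H]1[C@@H](O[Si](C)(C)C(C)(C)C)C/C(C)=C/C[C@@H](O[Si](C)(C)C(C)(C)C)/C(COC(=O)[C@H](C)CC)=C/[C@H]1OC(=O)[C@H](C)CC | intermediate
30 | methyl (3R,6R,7R,8S)-3,8-dihydroxy-6,15-bis{[(2R)-2-methylbutanoyl]oxy}germacra-1(10)E,4E,11(13)-trien-12-oate | C=C(C(=O)OC)[C@@H]1[C@@H](O)C/C(C)=C/C[C@@H](O)/C(COC(=O)[C@H](C)CC)=C/[C@H]1OC(=O)[C@H](C)CC | intermediate
31 | (3R,6R,7R,8S)-3-hydroxy-6,15-bis{[(2R)-2-methylbutanoyl]oxy}germacra-1(10)E,4E,11(13)-trien-12,8-olide (CNP0164325.1) | C=C1C(=O)O[C@H]2C/C(C)=C/C[C@@H](O)/C(COC(=O)[C@H](C)CC)=C/[C@@H](OC(=O)[C@H](C)CC)[C@H]12 | target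

**Step count**
Total step count: 13.
Longest linear sequence: 10 (geranyl acetate 5 through steps 2, 3, 4, 5, 6, 9, 10, 11, 12 and 13).

**Steps most likely to fail**

Step 12, the cationic ten-ring closure. The main risks are oligomerisation, capture of the cation by triflate or carboxylate, and loss of the TBS groups. The fallback separates ring closure from acyl transfer. It sets out from enal 25 and skips the acylal. The same C6–C7 bond is closed as an aldehyde Hosomi–Sakurai reaction on the Lewis acid–enal complex (BF3·OEt2 or SnCl4, CH2Cl2, −78 to −40 °C, slow addition). This gives methyl (3R,6R,7S,8S)-3,8-bis(TBSO)-6-hydroxy-15-{[(2R)-2-methylbutanoyl]oxy}germacra-1(10),4,11(13)-trien-12-oate F1. O6 is then acylated under acidic rather than alkoxide conditions (anhydride 26, catalytic TMSOTf, −40 °C), so that 6,12-lactonisation cannot compete. The sequence rejoins the route at 29.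

Step 9, the ligand-controlled addition. The risks are modest facial selectivity, β-acyloxy elimination from the alkenylchromium and O15 → O3 acyl shift. The fallback sets C3 by reagent-controlled reduction instead of addition, and sets out from 14.
- TBSCl and imidazole give the 4-O-TBS aldehyde F2.
- An achiral CrCl2/NiCl2 coupling with 21 gives the C9-epimeric allylic alcohols F3.
- Dess–Martin oxidation gives the cross-conjugated enone F4.
- Corey–Bakshi–Shibata reduction with the (S)-methyl oxazaborolidine and BH3·SMe2, in which the α-branched alkenyl group acts as the large substituent, gives the (9R)-alcohol F5.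
- F5 enters step 10 and rejoins the route at 23.

Step 6, the carbonylative formylation. The risks are direct hydrogenolysis of the allyl chloride and drift of the alkene into conjugation. The fallback adds C3 through an epoxide rearrangement instead of CO, and sets out from diol 11.
- MnO2 oxidises only the primary allylic alcohol, giving the enal F6.
- Dimethylsulfonium methylide (Corey–Chaykovsky) gives the vinyl oxirane F7.
- MgBr2·OEt2 triggers a Meinwald rearrangement (allylic C–O ionisation, 1,2-hydride shift) to the β,γ-unsaturated aldehyde, rejoining the route at 14.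

**Further compounds**
F1 | step 12 | methyl (3R,6R,7S,8S)-3,8-bis(TBSO)-6-hydroxy-15-{[(2R)-2-methylbutanoyl]oxy}germacra-1(10)E,4E,11(13)-trien-12-oate | C=C(C(=O)OC)[C@@H]1[C@@H](O[Si](C)(C)C(C)(C)C)C/C(C)=C/C[C@@H](O[Si](C)(C)C(C)(C)C)/C(COC(=O)[C@H](C)CC)=C/[C@H]1O
F2 | step 9 | methyl (2Z,4S,6E)-4-(TBSO)-6-methyl-9-oxo-2-[(trimethylsilyl)methyl]nona-2,6-dienoate | COC(=O)/C(C[Si](C)(C)C)=C/[C@@H](O[Si](C)(C)C(C)(C)C)C/C(C)=C/CC=O
F3 | step 9 | methyl (2Z,4S,6E,10E)-4-(TBSO)-12,12-diethoxy-9-hydroxy-6-methyl-10-({[(2R)-2-methylbutanoyl]oxy}methyl)-2-[(trimethylsilyl)methyl]dodeca-2,6,10-trienoate (C9 epimers) | COC(=O)/C(C[Si](C)(C)C)=C/[C@@H](O[Si](C)(C)C(C)(C)C)C/C(C)=C/CC(O)/C(COC(=O)[C@H](C)CC)=C/C(OCC)OCC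
F4 | step 9 | 9-oxo compound (enone) derived from F3 | COC(=O)/C(C[Si](C)(C)C)=C/[C@@H](O[Si](C)(C)C(C)(C)C)C/C(C)=C/CC(=O)/C(COC(=O)[C@H](C)CC)=C/C(OCC)OCC
F5 | step 9 | (9R)-alcohol, the 4-O-TBS ether of 22 | COC(=O)/C(C[Si](C)(C)C)=C/[C@@H](O[Si](C)(C)C(C)(C)C)C/C(C)=C/C[C@@H](O)/C(COC(=O)[C@H](C)CC)=C/C(OCC)OCC
F6 | step 6 | methyl (2Z,4S,6E)-4-hydroxy-6-methyl-8-oxo-2-[(trimethylsilyl)methyl]octa-2,6-dienoate | COC(=O)/C(C[Si](C)(C)C)=C/[C@@H](O)C/C(C)=C/C=O
F7 | step 6 | methyl (2Z,4S,6E)-4-hydroxy-6-methyl-7-(oxiran-2-yl)-2-[(trimethylsilyl)methyl]hepta-2,6-dienoate | COC(=O)/C(C[Si](C)(C)C)=C/[C@@H](O)C/C(C)=C/C1CO1
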